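The pitfall in setting teal beside the south run is to read the percent straight across. Both stand at 65 °C, and teal is asked at 2.5 min, the time of the last south reading, which shows 8.7% target; but the charge differs, 20 mM against 15 mM.

| flask | substrate | temperature | remark | time |
|---|---|---|---|---|
| north-east | 10 mM | 35 °C | run made earlier |  |
| south | 15 mM | 65 °C | run made earlier |  |
| teal | 20 mM | 65 °C |  | 2.5 min |
| amber | 20 mM | 90 °C |  | 2.5 min |
| ochre | 20 mM | 40 °C |  | 2.5 min |
| violet | 20 mM |  | at 90 °C until 2.0 min, from then on at 40 °C | 2.5 min |

| run | time / min | target / % | side product / % |
|---|---|---|---|
| north-east | 3.00 | 1.1 | 0 |
| north-east | 6.00 | 1.0 | 0 |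
| north-east | 8.00 | 2.0 | 0.7 |
| north-east | 12.0 | 2.6 | 0.1 |
| south | 0.667 | 4.0 | 0.4 |
| south | 1.33 | 5.5 | 0 |
| south | 2.00 | 7.5 | 1.0 |
| south | 2.50 | 8.7 | 0.7 |

(each reading ± 0.5 percentage points)

- in percentages every species weighs as the substrate in it: one target or isomer of the product counts as two
- in percentages every species weighs as the substrate in it: one side product counts as three

* the best flask by share of target in all that became target or side product or isomer of the product; "all alike" if 1.5 percentage points covers them all (teal / amber / ochre / violet / all alike)
* share of target in all that became target or side product or isomer of the product, teal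
* share of target in all that became target or side product or isomer of the product, amber
* share of target in all that became target or side product or isomer of the product, ochre
* share of target in all that became target or side product or isomer of the product, violet

At one temperature and time, a percent of the charge carries over unchanged if the step is first order. But one target counts as two substrate, so we take it that two substrate must meet, a second-order step as in step growth. The substrate concentration then sets the rate, and at one temperature, early in a run, the clock of a flask is the product of its charge c and its time t. From the last south reading we keep κ, the fraction of the charge turned into target per unit of c·t: 0.0387 M⁻¹ s⁻¹.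

Teal has the larger charge, so by our reckoning it reaches 11.6% target, not 8.7%. That is a gap of 2.9 percentage points against a scatter of 0.5 points. The last north-east reading gives its own κ at 35 °C, 0.00361 M⁻¹ s⁻¹, which puts 1.08% target in ochre. Ochre at 40 °C is warmer than the north-east run, so we expect it to pass that mark, which carries the scatter of a single reading. If what is lost is made from target, the share of target (the selectivity) should stand higher in the flask that holds less target over the same time, so we rank ochre above teal; our reckoning goes no further than that order.

The forecast gives 85% for teal, 79% for amber, 87% for ochre and 80% for violet, and names ochre as best: “I therefore expect lower shares in the hot flasks.”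

    2 substrate ⇌ target (K = 220 M⁻¹, k = 0.180 M⁻¹ s⁻¹, Ea = 80.0 kJ mol⁻¹, ΔH = 24.0 kJ mol⁻¹)
    substrate + target → side product (k = 0.0690 M⁻¹ s⁻¹, Ea = 84.0 kJ mol⁻¹)
    target ⇌ isomer of the product (K = 0.870, k = 0.00400 s⁻¹, Ea = 114 kJ mol⁻¹, ΔH = −5.00 kJ mol⁻¹)
    (constants at 90 °C)

The flasks give 96.3% for teal, 68.0% for amber, 99.7% for ochre and 72.5% for violet, with ochre the best. Teal holds 12.6% target, a little above the 11.6% from κ, and ochre holds 1.54%, above its mark of 1.08%. In ochre, the relaxation half-life of two substrate and target at the asked time, by that step alone and both ways together, is 46.5 min, and that of target and isomer of the product, by its step alone, is 10.6 h, both long against 2.5 min. At 2.50 min ochre still holds 98% of its charged substrate.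

The data come from a simulation for substances that don't exist, noise included.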